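Which flask ends higher after 1.0 h, south with everything together at the start, or east with its starting material in portions?

| setting | Saturday's | Sunday's | south | east |
|---|---|---|---|---|
| starting material | 0.20 M (in portions, 4) | 0.20 M (in portions, 4) | 0.20 M | 0.20 M (in portions, 4) |
| protic impurity | 0.010 M | 0.010 M | 0.0100 M | 0.0100 M |
| enzyme | 0.050 mM | 0.20 mM | 0.10 mM | 0.10 mM |
| remark | run made earlier; portions every 5.0 min | run made earlier; portions every 5.0 min | everything together at the start | the portions of starting material follow each other after 5.0 min, the first at the start |
| time |  |  | 1.0 h | 1.0 h |

| run | time / min | product / % | starting material / % |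
|---|---|---|---|
| Saturday's | 10.0 | 6 | 40 |
| Saturday's | 20.0 | 15 | 78 |
| Saturday's | 30.0 | 18 | 71 |
| Saturday's | 40.0 | 34 | 65 |
| Saturday's | 50.0 | 35 | 55 |
| Sunday's | 4.00 | 4 | 14 |
| Sunday's | 12.0 | 18 | 49 |
| Sunday's | 20.0 | 45 | 49 |
| Sunday's | 30.0 | 68 | 29 |
| Sunday's | 50.0 | 93 | 6 |

(standard deviation of a reading: 2 percentage points)

- which one finishes higher in amount of product, in percent of the starting material charged ("neither" within 2 percentage points) (south / east / neither)
- amount of product at the end, in percent of the starting material charged, south
- amount of product at the end, in percent of the starting material charged, east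

I want one clock for flasks that differ in enzyme and in feeding. In a portioned flask, the charge arrives on average 7.50 min after the start, and in south it arrives at the start. I define Sunday-minutes, u, as the time since that mean arrival multiplied by the flask's enzyme over Sunday's enzyme, which gives south 30.0 min.

Does this clock join the two runs? Saturday's reading at 50.0 min has u = 10.6 min, and Sunday's at 20.0 min has u = 12.5 min. Their products, 35% and 45%, stand in a ratio of 1.29, against 1.18 for their u, so with readings this scattered I accept one curve.

Where do the two flasks fall on it? East has u = 26.2 min. Sunday's last two readings, 68% at u = 22.5 min and 93% at u = 42.5 min, bracket both flasks. Interpolating, I reckon south at 77.4% and east at 72.7%. That gap of 4.7 percentage points is more than the margin, so I choose south.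

The forecast also says south, with 74% for south and 70% for east, and its ground for that order is that “East runs at lower substrate for the first 15 min”.

South ends at 78.8% and east at 74.7%, a gap of 4.1 points across the 3.80 min of u between them.

starting material + protic impurity → quenched substrate (k = 33.0 L mol⁻¹ min⁻¹); starting material + enzyme ⇌ complex (K = 6.10 L mol⁻¹, k = 17000 L mol⁻¹ min⁻¹); enzyme → spent catalyst (k = 2.50 × 10⁻⁵ min⁻¹); complex → enzyme + product (k = 76.0 min⁻¹) Spent catalyst in south stands at 0.0981% of the enzyme charged, and its formation makes no difference. A further flask, like south but with 0.0250 mM of enzyme, has u = 7.50 min. Saturday's run reaches that u at 37.5 min, between its readings of 18% and 34%, and the further flask gives 27.8%.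

Readings and results are calculated on assumed constants; scatter was added.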